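In percent of the substrate charged, the sum of the two readings I can add up, substrate and target, barely moves from one sample to the next.

all flasks: substrate 1.4 M; free catalyst 5 mol%
- gamma: coupling partner 2 equiv (in portions, 4); the very flask that is asked about, followed so far; portions every 0.60 s
- flask: coupling partner 2.00 equiv (in portions, 4); the portions of coupling partner follow each other after 0.60 s, the first at the start; time 6.0 min

gamma run (percent of the substrate charged)

| time / s | substrate / % | target / % |
|---|---|---|
| 10.0 | 17.7 | 26.0 |
| 15.0 | 9.8 | 32.5 |
| 25.0 | 3.0 | 41.1 |
| 40.0 | 0.2 | 43.9 |
| 60.0 | 0 | 45.1 |
| 120 | 0.2 | 43.6 |

(scatter of a reading: 1 percentage point)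

- the reaction counts as stopped when no species that holds the substrate changes by six tenths of a point or more over the second half of the time

- which holds at 6.0 min: what has brought the reaction to rest, or that it has not come to rest (the coupling partner has run out first / all of the substrate has reacted / no working catalyst is left / it is still moving)
- share of the substrate used up at 6.0 min
- target at 6.0 min, in percent of the substrate charged

Note for the bench; the gamma run is this same flask, followed so far.

1. Now: at 120 s the flask reads substrate 0.2 % and target 43.6 %.
2. Frozen: the mean of c(substrate) + c(target) over the six readings is 43.8 %. I call this the kept share, target made plus substrate still able to become target. Once substrate is gone, it is the selectivity to target.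
3. Lost: the remaining 56.2 % has left that sum before the first sample, at 10.0 s.
4. When you come: substrate reads 0.2 % by 40.0 s, and 6.0 min is later than that. So I expect target equal to the kept share, 43.8 %.
5. Leave it alone: the last two target readings differ by less than twice the scatter, so I read no drift in them.

The forecast gives all of the substrate has reacted, conversion 100 % and target 44.3 %, a little above my 43.8 %. Its ground: “The reaction has stopped because the substrate is exhausted”.

The flask gives all of the substrate has reacted, conversion 100 % and target 43.5 %.

    catalyst intermediate C → free catalyst + target (k = 0.930 /s)
    2 substrate → homo dimer (k = 0.0840 /M/s)
    coupling partner + free catalyst → catalyst intermediate A (k = 14.0 /M/s)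
    substrate + catalyst intermediate A → catalyst intermediate B (k = 2.60 /M/s)
    catalyst intermediate B → catalyst intermediate C (k = 33.0 /s)
    substrate → decomposition product (k = 4.10 × 10⁻⁵ /s)

The kept share falls short of the whole charge because of the conversion of substrate into homo dimer: the run without that step ends at 99.9 % target instead of 43.5 %. Scaling 43.8 % in proportion to loading for a neighbour flask, charged like this one except for 3 mol% of free catalyst, gives 26.3 %. The neighbour flask holds more target than that, 34.3 %, and at 6.00 min its homo dimer stands at 65.7 % of the substrate charged.

(The readings are calculated on assumed constants, noise included.)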